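## Retrosynthetic overview

1. The target comes from its tetrabenzyl ether by hydrogenolysis. The ketone C(=O)–C(aryl) bond on ring D (the acylphloroglucinol ring) is cut to give 9-phenylnonanoic acid and an aryne of ring D, generated from a 2-(trimethylsilyl)aryl triflate that already carries the complete cis-flavan.
2. Enabling feature: on ring D the acyl-bearing carbon lies between two oxygen-bearing ring carbons. The C–acyl bond and the neighbouring C–OH bond are made together by aryne insertion into the C–O bond of the acid (the oxygen originally at that carbon leaves as triflate). The other oxygen (as OBn) sits beside the triple bond and decides which aryne carbon takes O and which takes the acyl group.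
3. The aryne precursor comes from a bromophenol, and this from the cis-(2R,4R)-flavan. The flavan is made by a chiral-acid-catalysed oxa-[4+2] cycloaddition of an ortho-quinone methide (ring A carbonyl oxygen, C4 carrying ring D) with 4-benzyloxystyrene (ring B). This closes ring C and sets C2 and C4.
4. The quinone methide precursor is a benzhydrol from a ring-D aldehyde and an ortho-lithiated ring-A phenoxide. The aldehyde comes from 3,5-bis(benzyloxy)phenol by para-formylation, bromination and silylation.
5. Ring order: rings A, B and D are bought as benzene rings. Ring C (the pyran) is the only ring formed (step 5). The key step forms no ring but two bonds on ring D.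

Key step: step 8

Remark: the (R)-configured acid catalyst is written for step 5 on the assumption that it gives the (2R,4R) series; if the sense of induction is the opposite, its (S)-antipode is used.

## Route

Step 1
Reactants: 1 3,5-bis(benzyloxy)phenol
Product: 3 2,6-bis(benzyloxy)-4-hydroxybenzaldehyde, via aryl iminium chloride 2 (not isolated)
Conditions: POCl3, DMF, MeCN, 0 °C to rt; then H2O, 50 °C
Reagents that add atoms: N,N-dimethylformamide, CN(C)C=O; water, O
Why: Vilsmeier–Haack formylation should go mainly to the position para to the free hydroxyl and between the two benzyloxy groups, as known for the dimethoxy analogue, and the minor ortho isomer is removed by crystallisation or chromatography.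

Step 2
Reactants: 3 2,6-bis(benzyloxy)-4-hydroxybenzaldehyde
Product: 4 2,6-bis(benzyloxy)-3-bromo-4-hydroxybenzaldehyde
Conditions: NBS (1.0 equiv), CH2Cl2, −20 to 0 °C
Reagents that add atoms: N-bromosuccinimide, O=C1CCC(=O)N1Br
Why: Electrophilic aromatic bromination has only the two equivalent positions ortho to the hydroxyl to choose from, so one equivalent of NBS at low temperature should give the single monobromide.

Step 3
Reactants: 4 2,6-bis(benzyloxy)-3-bromo-4-hydroxybenzaldehyde
Product: 5 2,6-bis(benzyloxy)-3-bromo-4-[(triisopropylsilyl)oxy]benzaldehyde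
Conditions: TIPSCl, imidazole, DMF, rt
Reagents that add atoms: chlorotri(propan-2-yl)silane, CC(C)[Si](Cl)(C(C)C)C(C)C
Why: O-silylation masks the phenol, which would otherwise quench the organolithium of step 4 and deactivate the aldehyde as a para-phenoxide, with a group that survives aryllithium addition and the acid catalysis of step 5.

Step 4
Reactants: 5 2,6-bis(benzyloxy)-3-bromo-4-[(triisopropylsilyl)oxy]benzaldehyde, 6 5-(benzyloxy)-2-bromophenol
Product: 8 [4-(benzyloxy)-2-hydroxyphenyl]{2,6-bis(benzyloxy)-3-bromo-4-[(triisopropylsilyl)oxy]phenyl}methanol (racemic), via lithium 2-lithiophenoxide 7 (not isolated)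
Conditions: 6, n-BuLi (2.0 equiv), Et2O, 0 °C to rt; then 5, THF, −78 to 0 °C; H2O
Reagents that add atoms: none
Why: O–H deprotonation and bromine–lithium exchange give the ortho-lithiated phenoxide, whose 1,2-addition to the aldehyde is much faster than exchange with the aryl bromide of 5; the carbinol configuration is irrelevant because the centre becomes planar in step 5.

Step 5
Reactants: 8 [4-(benzyloxy)-2-hydroxyphenyl]{2,6-bis(benzyloxy)-3-bromo-4-[(triisopropylsilyl)oxy]phenyl}methanol, 9 4-(benzyloxy)styrene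
Product: 11 (2R,4R)-7-(benzyloxy)-2-[4-(benzyloxy)phenyl]-4-{2,6-bis(benzyloxy)-3-bromo-4-[(triisopropylsilyl)oxy]phenyl}chromane, via ortho-quinone methide 10 (not isolated)
Conditions: (R)-3,3′-bis(2,4,6-triisopropylphenyl)-H8-BINOL N-triflylphosphoramide (5 mol%), 9 (3 equiv), 4 Å MS, CH2Cl2, −40 °C
Reagents that add atoms: none
Why: Chiral Brønsted acid-catalysed dehydration gives the catalyst-bound ortho-quinone methide, which should undergo an inverse-electron-demand oxa-Diels–Alder reaction with the electron-rich styrene through an endo transition state (2,4-cis), the catalyst pocket shielding one face of the methide so that C4 and, through the endo approach, C2 are both set as R.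

Step 6
Reactants: 11 (2R,4R)-7-(benzyloxy)-2-[4-(benzyloxy)phenyl]-4-{2,6-bis(benzyloxy)-3-bromo-4-[(triisopropylsilyl)oxy]phenyl}chromane
Product: 12 (2R,4R)-7-(benzyloxy)-2-[4-(benzyloxy)phenyl]-4-[2,6-bis(benzyloxy)-3-bromo-4-hydroxyphenyl]chromane
Conditions: TBAF, AcOH, THF, 0 °C
Reagents that add atoms: none
Why: Buffered fluoride desilylation of the aryl silyl ether should leave the benzyl ethers, the aryl bromide and both stereocentres untouched.

Step 7
Reactants: 12 (2R,4R)-7-(benzyloxy)-2-[4-(benzyloxy)phenyl]-4-[2,6-bis(benzyloxy)-3-bromo-4-hydroxyphenyl]chromane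
Product: 15 (2R,4R)-7-(benzyloxy)-2-[4-(benzyloxy)phenyl]-4-[2,6-bis(benzyloxy)-4-(trifluoromethanesulfonyloxy)-3-(trimethylsilyl)phenyl]chromane, via aryl trimethylsilyl ether 13 (not isolated), via C-silylated lithium phenoxide 14 (not isolated)
Conditions: HMDS, THF, 65 °C, then evaporation; n-BuLi, THF, −100 to −78 °C; Tf2O, −78 to 0 °C
Reagents that add atoms: hexamethyldisilazane, C[Si](C)(C)N[Si](C)(C)C; trifluoromethanesulfonic anhydride, O=S(=O)(OS(=O)(=O)C(F)(F)F)C(F)(F)F
Why: The standard one-pot sequence of O-silylation, bromine–lithium exchange, retro-Brook 1,3 O-to-C silyl shift and O-triflation should give the 2-silylaryl triflate, the low temperature keeping the aryllithium from deprotonating benzylic positions.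

Step 8
Reactants: 15 (2R,4R)-7-(benzyloxy)-2-[4-(benzyloxy)phenyl]-4-[2,6-bis(benzyloxy)-4-(trifluoromethanesulfonyloxy)-3-(trimethylsilyl)phenyl]chromane, 16 9-phenylnonanoic acid
Product: 19 1-{2,4-bis(benzyloxy)-3-[(2R,4R)-7-(benzyloxy)-2-(4-(benzyloxy)phenyl)chroman-4-yl]-6-hydroxyphenyl}-9-phenylnonan-1-one, via 3-benzyloxy aryne 17 (not isolated), via ortho-cesiated aryl ester 18 (not isolated)
Conditions: 16 (1.5 equiv), CsF (4 equiv), THF, 125 °C, sealed tube
Reagents that add atoms: none
Why: Fluoride removes the trimethylsilyl group and triflate leaves, giving the aryne on ring D; the carboxylate of 16 adds through oxygen to the aryne carbon whose neighbour is C–H (remote from the benzyloxy group), because the benzyloxy-bearing carbon beside the triple bond polarises the aryne so that the developing carbanion sits next to that inductively withdrawing oxygen, and the resulting aryl anion attacks the ester carbonyl and collapses with C–O cleavage (anionic ortho-Fries 1,3-acyl shift), which forms the acyl C–aryl C bond and leaves the carboxylate oxygen as the new ortho phenoxide. The closest known reaction type is the insertion of arynes from 2-silylaryl triflates into the C–O bond of carboxylic acids to give ortho-hydroxyaryl ketones, with the regiochemistry established for 3-alkoxybenzynes. No ring of the target is closed; the only ring involved is a transient four-membered oxetanolate from 4-exo-trig attack of the aryl anion on the ester carbonyl, which opens at once. No stereocentre is created, and C2 and C4 should be untouched because the medium contains no Lewis or Brønsted acid that could ionise the C4–aryl bond. The step needs regioselectivity, secured by the benzyloxy group on one side of the triple bond and hydrogen on the other, and it needs the acyl shift to outrun protonation of the aryl anion and O-arylation of the product phenoxide by a second aryne, which the high temperature, the excess CsF and the excess of acid over aryne precursor should favour.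

Step 9
Reactants: 19 1-{2,4-bis(benzyloxy)-3-[(2R,4R)-7-(benzyloxy)-2-(4-(benzyloxy)phenyl)chroman-4-yl]-6-hydroxyphenyl}-9-phenylnonan-1-one
Product: 20 1-{2,4,6-trihydroxy-3-[(2R,4R)-7-hydroxy-2-(4-hydroxyphenyl)chroman-4-yl]phenyl}-9-phenylnonan-1-one (CNP0175574.1)
Conditions: H2 (1 atm), Pd/C, EtOAc–MeOH, rt
Reagents that add atoms: none
Why: Hydrogenolysis of the four benzyl ethers under neutral conditions should leave the hydrogen-bonded ortho-hydroxyaryl ketone and the chroman C–O bond intact and cannot epimerise C2 or C4.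

## Compound list

1 | 3,5-bis(benzyloxy)phenol | Oc1cc(OCc2ccccc2)cc(OCc2ccccc2)c1 | starting material
2 | [2,6-bis(benzyloxy)-4-hydroxybenzylidene]dimethyliminium chloride | C[N+](C)=Cc1c(OCc2ccccc2)cc(O)cc1OCc1ccccc1.[Cl-] | intermediate (not isolated)
3 | 2,6-bis(benzyloxy)-4-hydroxybenzaldehyde | O=Cc1c(OCc2ccccc2)cc(O)cc1OCc1ccccc1 | intermediate
4 | 2,6-bis(benzyloxy)-3-bromo-4-hydroxybenzaldehyde | O=Cc1c(OCc2ccccc2)cc(O)c(Br)c1OCc1ccccc1 | intermediate
5 | 2,6-bis(benzyloxy)-3-bromo-4-[(triisopropylsilyl)oxy]benzaldehyde | O=Cc1c(OCc2ccccc2)cc(O[Si](C(C)C)(C(C)C)C(C)C)c(Br)c1OCc1ccccc1 | intermediate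
6 | 5-(benzyloxy)-2-bromophenol | Oc1cc(OCc2ccccc2)ccc1Br | starting material
7 | lithium 5-(benzyloxy)-2-lithiophenoxide | [Li]Oc1cc(OCc2ccccc2)ccc1[Li] | intermediate (not isolated)
8 | [4-(benzyloxy)-2-hydroxyphenyl]{2,6-bis(benzyloxy)-3-bromo-4-[(triisopropylsilyl)oxy]phenyl}methanol (racemic) | OC(c1ccc(OCc2ccccc2)cc1O)c1c(OCc2ccccc2)cc(O[Si](C(C)C)(C(C)C)C(C)C)c(Br)c1OCc1ccccc1 | intermediate
9 | 4-(benzyloxy)styrene | C=Cc1ccc(OCc2ccccc2)cc1 | starting material
10 | ortho-quinone methide: 3-(benzyloxy)-6-{2,6-bis(benzyloxy)-3-bromo-4-[(triisopropylsilyl)oxy]benzylidene}cyclohexa-2,4-dien-1-one | O=C1C=C(OCc2ccccc2)C=CC1=Cc1c(OCc2ccccc2)cc(O[Si](C(C)C)(C(C)C)C(C)C)c(Br)c1OCc1ccccc1 | intermediate (not isolated)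
11 | (2R,4R)-7-(benzyloxy)-2-[4-(benzyloxy)phenyl]-4-{2,6-bis(benzyloxy)-3-bromo-4-[(triisopropylsilyl)oxy]phenyl}chromane | Brc1c(O[Si](C(C)C)(C(C)C)C(C)C)cc(OCc2ccccc2)c([C@@H]2C[C@H](c3ccc(OCc4ccccc4)cc3)Oc3cc(OCc4ccccc4)ccc32)c1OCc1ccccc1 | intermediate
12 | (2R,4R)-7-(benzyloxy)-2-[4-(benzyloxy)phenyl]-4-[2,6-bis(benzyloxy)-3-bromo-4-hydroxyphenyl]chromane | Brc1c(O)cc(OCc2ccccc2)c([C@@H]2C[C@H](c3ccc(OCc4ccccc4)cc3)Oc3cc(OCc4ccccc4)ccc32)c1OCc1ccccc1 | intermediate
13 | trimethylsilyl ether of 12 | Brc1c(O[Si](C)(C)C)cc(OCc2ccccc2)c([C@@H]2C[C@H](c3ccc(OCc4ccccc4)cc3)Oc3cc(OCc4ccccc4)ccc32)c1OCc1ccccc1 | intermediate (not isolated)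
14 | lithium 3,5-bis(benzyloxy)-4-[(2R,4R)-7-(benzyloxy)-2-(4-(benzyloxy)phenyl)chroman-4-yl]-2-(trimethylsilyl)phenoxide | C[Si](C)(C)c1c(O[Li])cc(OCc2ccccc2)c([C@@H]2C[C@H](c3ccc(OCc4ccccc4)cc3)Oc3cc(OCc4ccccc4)ccc32)c1OCc1ccccc1 | intermediate (not isolated)
15 | (2R,4R)-7-(benzyloxy)-2-[4-(benzyloxy)phenyl]-4-[2,6-bis(benzyloxy)-4-(trifluoromethanesulfonyloxy)-3-(trimethylsilyl)phenyl]chromane | C[Si](C)(C)c1c(OS(=O)(=O)C(F)(F)F)cc(OCc2ccccc2)c([C@@H]2C[C@H](c3ccc(OCc4ccccc4)cc3)Oc3cc(OCc4ccccc4)ccc32)c1OCc1ccccc1 | intermediate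
16 | 9-phenylnonanoic acid | OC(=O)CCCCCCCCc1ccccc1 | starting material
17 | aryne of ring D: 3,5-bis(benzyloxy)-4-[(2R,4R)-7-(benzyloxy)-2-(4-(benzyloxy)phenyl)chroman-4-yl]benzyne | C1#CC=C(OCc2ccccc2)C([C@@H]2C[C@H](c3ccc(OCc4ccccc4)cc3)Oc3cc(OCc4ccccc4)ccc32)=C1OCc1ccccc1 | intermediate (not isolated)
18 | ortho-cesiated aryl 9-phenylnonanoate | [Cs]c1c(OC(=O)CCCCCCCCc2ccccc2)cc(OCc2ccccc2)c([C@@H]2C[C@H](c3ccc(OCc4ccccc4)cc3)Oc3cc(OCc4ccccc4)ccc32)c1OCc1ccccc1 | intermediate (not isolated)
19 | 1-{2,4-bis(benzyloxy)-3-[(2R,4R)-7-(benzyloxy)-2-(4-(benzyloxy)phenyl)chroman-4-yl]-6-hydroxyphenyl}-9-phenylnonan-1-one | O=C(CCCCCCCCc1ccccc1)c1c(O)cc(OCc2ccccc2)c([C@@H]2C[C@H](c3ccc(OCc4ccccc4)cc3)Oc3cc(OCc4ccccc4)ccc32)c1OCc1ccccc1 | intermediate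
20 | 1-{2,4,6-trihydroxy-3-[(2R,4R)-7-hydroxy-2-(4-hydroxyphenyl)chroman-4-yl]phenyl}-9-phenylnonan-1-one | O=C(CCCCCCCCc1ccccc1)c1c(O)cc(O)c([C@@H]2C[C@H](c3ccc(O)cc3)Oc3cc(O)ccc32)c1O | target

## Step count and risks

Total step count: 9. Longest linear sequence: 9 steps (1 to 20); compounds 6, 9 and 16 enter as purchased partners.

Steps most likely to fail:

**Step 8.** The aryl anion may be protonated before the acyl shift (leaving the aryl ester without the C–C bond), the product phenoxide may add to a second aryne, or the regiochemistry of carboxylate addition may erode. The fallback sets out from 12 and comes back at 19. Acid 16 is converted with oxalyl chloride and catalytic DMF into 9-phenylnonanoyl chloride F1, which acylates phenol 12 (Et3N, DMAP, CH2Cl2) to the ortho-bromoaryl ester F2. Bromine–lithium exchange with n-BuLi in THF at −100 °C then gives the ortho-lithiated aryl ester F3, which undergoes the anionic ortho-Fries 1,3-acyl shift and gives 19 on protonation. The same aryl anion is thus reached from the bromide by known chemistry and without an aryne.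

**Step 5.** Facial and endo selectivity may be poor because the quinone methide carries a twisted aryl group with two ortho substituents, and the electron-rich styrene may oligomerise under acid. The fallback sets out from 8 and comes back at 11. An achiral acid (diphenyl phosphate, CH2Cl2, 0 °C) should give the racemic cis-flavan, that is 11 together with its (2S,4S)-antipode F4, and preparative chromatography on a chiral stationary phase separates 11. The absolute configuration then comes from resolution, not from catalyst control.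

**Step 7.** The O-to-C silyl shift may be incomplete, the aryllithium may deprotonate a neighbouring benzylic position, or triflation of the hindered phenoxide may stall. The fallback sets out from 12 and comes back at 20. O-Benzylation (BnBr, K2CO3, DMF) gives the pentabenzyl aryl bromide F5, and n-BuLi in THF at −78 °C gives the aryllithium F6. Acylation of F6 with N-methoxy-N-methyl-9-phenylnonanamide F7 (from 16, N,O-dimethylhydroxylamine hydrochloride and a carbodiimide) gives the pentabenzyl ketone F8. Hydrogenolysis as in step 9 then gives 20.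

## Further compounds

F1 | step 8 | 9-phenylnonanoyl chloride | O=C(Cl)CCCCCCCCc1ccccc1
F2 | step 8 | 3,5-bis(benzyloxy)-4-[(2R,4R)-7-(benzyloxy)-2-(4-(benzyloxy)phenyl)chroman-4-yl]-2-bromophenyl 9-phenylnonanoate | O=C(CCCCCCCCc1ccccc1)Oc1cc(OCc2ccccc2)c([C@@H]2C[C@H](c3ccc(OCc4ccccc4)cc3)Oc3cc(OCc4ccccc4)ccc32)c(OCc2ccccc2)c1Br
F3 | step 8 | ortho-lithiated aryl 9-phenylnonanoate | [Li]c1c(OC(=O)CCCCCCCCc2ccccc2)cc(OCc2ccccc2)c([C@@H]2C[C@H](c3ccc(OCc4ccccc4)cc3)Oc3cc(OCc4ccccc4)ccc32)c1OCc1ccccc1
F4 | step 5 | (2S,4S)-7-(benzyloxy)-2-[4-(benzyloxy)phenyl]-4-{2,6-bis(benzyloxy)-3-bromo-4-[(triisopropylsilyl)oxy]phenyl}chromane | Brc1c(O[Si](C(C)C)(C(C)C)C(C)C)cc(OCc2ccccc2)c([C@H]2C[C@@H](c3ccc(OCc4ccccc4)cc3)Oc3cc(OCc4ccccc4)ccc32)c1OCc1ccccc1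
F5 | step 7 | (2R,4R)-7-(benzyloxy)-2-[4-(benzyloxy)phenyl]-4-[2,4,6-tris(benzyloxy)-3-bromophenyl]chromane | Brc1c(OCc2ccccc2)cc(OCc2ccccc2)c([C@@H]2C[C@H](c3ccc(OCc4ccccc4)cc3)Oc3cc(OCc4ccccc4)ccc32)c1OCc1ccccc1
F6 | step 7 | {2,4,6-tris(benzyloxy)-3-[(2R,4R)-7-(benzyloxy)-2-(4-(benzyloxy)phenyl)chroman-4-yl]phenyl}lithium | [Li]c1c(OCc2ccccc2)cc(OCc2ccccc2)c([C@@H]2C[C@H](c3ccc(OCc4ccccc4)cc3)Oc3cc(OCc4ccccc4)ccc32)c1OCc1ccccc1
F7 | step 7 | N-methoxy-N-methyl-9-phenylnonanamide | CON(C)C(=O)CCCCCCCCc1ccccc1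
F8 | step 7 | 1-{2,4,6-tris(benzyloxy)-3-[(2R,4R)-7-(benzyloxy)-2-(4-(benzyloxy)phenyl)chroman-4-yl]phenyl}-9-phenylnonan-1-one | O=C(CCCCCCCCc1ccccc1)c1c(OCc2ccccc2)cc(OCc2ccccc2)c([C@@H]2C[C@H](c3ccc(OCc4ccccc4)cc3)Oc3cc(OCc4ccccc4)ccc32)c1OCc1ccccc1
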